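**Retrosynthetic overview**

1. 34 ⇐ ketone 31 (Corey–Chaykovsky methylene transfer at C12, then unmasking of the C15 formyl group) ⇐ aldehyde 27, the first compound with the bicyclo[9.3.1] skeleton.
2. 27 ⇐ epoxide 26 of a bicyclo[9.3.2]hexadecatriene: Lewis-acid epoxide-to-aldehyde rearrangement in which C11 shifts from C16 to C15. The cycloheptane C1–C14–C13–C12–C11–C16–C15 contracts to the cyclohexane C1–C14–C13–C12–C11–C15 (and the 13-membered ring to the 12-membered one) while C16 becomes the formyl carbon.
3. 26 ⇐ 24 (hydroxyl-directed epoxidation) ⇐ 21 (B-alkyl Suzuki macrocyclisation, C8–C9); both Z alkenes come from Stork–Zhao iodo-olefination followed by Suzuki coupling (C3=C4/C4–C5 and C7=C8/C8–C9).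
4. Cycloheptene core 14 ⇐ Johnson–Claisen rearrangement (C1–C2 bond, chirality transfer from C16–O) ⇐ Rubottom oxidation and anti conjugate addition on (R)-4-silyloxycyclohept-2-enone 4 ⇐ cyclohepta-1,3-diene 1 (endoperoxide, asymmetric Kornblum–DeLaMare rearrangement).
5. Ring order: seven-membered carbocycle (present from 1), 13-membered ring (step 14), cyclohexane and 12-membered ring together (step 18), oxirane (step 22). Enabling feature: C15 is a quaternary ring carbon that bears the formyl group and lies between the ring methines C1 and C11, so the formyl carbon C16 can be a ring atom of a cycloheptene 15,16-epoxide that leaves the ring when C11 migrates.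

Key step: step 18

Labels: the bicyclo[9.3.1]pentadecane numbering of the target is used for all compounds. C1 and C11 are the ring methines, C2–C10 the nine-carbon bridge (Z alkenes C3=C4 and C7=C8, methyl groups on C4 and C8), C12 the spiro carbon, C13 and C14 ring methylenes, C15 the quaternary carbon; C16 is the formyl carbon.

Remark on the configuration: the structure is taken as written, i.e. C2 (on C1) and C10 (on C11) are trans on the cyclohexane, the formyl group is cis to C2, the oxirane oxygen is cis to C10, and both ring alkenes are Z.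

**Route**

Step 1
Reactants: 1 cyclohepta-1,3-diene
Product: 2 6,7-dioxabicyclo[3.2.2]non-8-ene (meso endoperoxide)
Conditions: O2, tetraphenylporphyrin (cat.), visible light, CH2Cl2, 0 °C
Reagents that add atoms: dioxygen, O=O
Why: Singlet-oxygen [4+2] cycloaddition (photooxygenation) of the cisoid ring diene should give the meso cis-1,4-endoperoxide, which oxygenates the carbons that become C15 and C12.

Step 2
Reactants: 2 6,7-dioxabicyclo[3.2.2]non-8-ene
Product: 3 (R)-4-hydroxycyclohept-2-en-1-one
Conditions: cinchona-derived bifunctional amine catalyst (9-O-acetyl-6'-hydroxy type, 5 mol %, pseudoenantiomer chosen for the R alcohol), CH2Cl2, rt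
Reagents that add atoms: none
Why: Base-catalysed Kornblum–DeLaMare rearrangement: the chiral amine removes one of the two enantiotopic peroxide α-hydrogens with O–O cleavage, so desymmetrisation of the meso peroxide should set the C12 carbinol centre under catalyst control.

Step 3
Reactants: 3 (R)-4-hydroxycyclohept-2-en-1-one
Product: 4 (R)-4-(tert-butyldimethylsilyloxy)cyclohept-2-en-1-one
Conditions: TBSCl, imidazole, DMF, 0 °C to rt
Reagents that add atoms: tert-butyldimethylsilyl chloride, CC(C)(C)[Si](C)(C)Cl
Why: Imidazole-promoted silylation protects the allylic alcohol and turns it into the bulky group that steers the conjugate addition.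

Step 4
Reactants: 4 (R)-4-(tert-butyldimethylsilyloxy)cyclohept-2-en-1-one
Product: 5 triethylsilyl enol ether (C15–OTES, C15=C16; 11-vinyl trans to 12-OTBS)
Conditions: CH2=CHMgBr, CuBr·SMe2 (10 mol %), Et3SiCl, THF, −78 °C
Reagents that add atoms: vinylmagnesium bromide, C=C[Mg]Br; chlorotriethylsilane, CC[Si](CC)(CC)Cl
Why: Copper-catalysed conjugate addition with in situ silyl trapping should deliver the vinyl group anti to the adjacent C12 silyloxy group, setting C11 and giving the enol ether regiospecifically at C15=C16.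

Step 5
Reactants: 5 triethylsilyl enol ether
Product: 7 α-triethylsilyloxy ketone (C15 ketone; 16-OTES cis to 12-OTBS; both trans to the 11-vinyl group), via silyloxy oxirane 6 (not isolated)
Conditions: mCPBA, NaHCO3, CH2Cl2, −20 °C
Reagents that add atoms: 3-chloroperbenzoic acid, OOC(=O)c1cccc(Cl)c1
Why: Rubottom oxidation: the peracid should epoxidise only the electron-rich enol ether, from the face anti to the neighbouring vinyl group, and the silyloxy oxirane opens with 1,4-silyl shift, setting C16–O trans to vinyl.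

Step 6
Reactants: 7 α-triethylsilyloxy ketone
Product: 8 enol triflate (C15–OTf, C15=C1)
Conditions: KN(SiMe3)2, THF, −78 °C; then PhNTf2
Reagents that add atoms: N-phenylbis(trifluoromethanesulfonimide), O=S(=O)(N(c1ccccc1)S(=O)(=O)C(F)(F)F)C(F)(F)F
Why: Kinetic enolisation by the hindered amide base at the unsubstituted C1 methylene (not at the oxygenated, flanked C16–H) followed by O-sulfonylation (enol triflate formation) fixes the C15=C1 alkene.

Step 7
Reactants: 8 enol triflate; 9 5-bromo-2-methylpent-2-ene
Product: 12 allylic alcohol (16-OH cis to 12-OTBS; C15 carries the 4-methylpent-3-enyl chain), via Grignard reagent 10 (not isolated), via triethylsilyl ether 11 (not isolated)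
Conditions: 9, Mg, THF; then 8, Fe(acac)3 (5 mol %), THF/NMP, −20 °C; then PPTS, MeOH, 0 °C
Reagents that add atoms: none
Why: Iron-catalysed alkenyl triflate–alkyl Grignard cross-coupling (Kumada type) installs the side chain on C15 without touching silyl ethers or alkenes, and mild acid methanolysis then removes only the more labile allylic triethylsilyl ether.

Step 8
Reactants: 12 allylic alcohol
Product: 14 ethyl ester (C1–CH2CO2Et cis to 12-OTBS and trans to the 11-vinyl group; C15=C16), via ketene acetal 13 (not isolated)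
Conditions: CH3C(OEt)3, EtCO2H (cat.), 135 °C
Reagents that add atoms: triethyl orthoacetate, CCOC(C)(OCC)OCC
Why: Johnson–Claisen rearrangement: the ketene acetal formed at the C16 hydroxyl undergoes a suprafacial [3,3] shift, so the C1–C2 bond forms on the face that carried the C16 oxygen, which sets C1 and moves the alkene to C15=C16.

Step 9
Reactants: 14 ethyl ester
Product: 15 aldehyde (C3 = CHO)
Conditions: i-Bu2AlH, CH2Cl2, −78 °C
Reagents that add atoms: none
Why: Partial reduction of the ester by the aluminium hydride at low temperature (stable tetrahedral aluminate) should stop at the aldehyde.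

Step 10
Reactants: 15 aldehyde
Product: 16 Z alkenyl iodide (C3=C4, iodine on C4 cis to C2)
Conditions: [Ph3PCH(I)CH3]I, NaN(SiMe3)2, THF, −78 °C
Reagents that add atoms: (1-iodoethyl)triphenylphosphonium iodide, CC(I)[P+](c1ccccc1)(c1ccccc1)c1ccccc1.[I-]
Why: Stork–Zhao olefination (Wittig reaction of the α-iodo ylide) should give the Z iodoalkene, which fixes the geometry of the C3=C4 alkene.

Step 11
Reactants: 16 Z alkenyl iodide; 17 3,3-dimethoxyprop-1-ene
Product: 19 dimethyl acetal (C7), via alkylborane 18 (not isolated)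
Conditions: 17, 9-BBN-H, THF, rt; then 16, PdCl2(dppf) (5 mol %), AsPh3, Cs2CO3, DMF/H2O, rt
Reagents that add atoms: none
Why: B-alkyl Suzuki–Miyaura coupling: anti-Markovnikov hydroboration of 17 gives the primary alkylborane, which couples with the alkenyl iodide with retention to give the Z-trisubstituted C3=C4 alkene and add C5–C7.

Step 12
Reactants: 19 dimethyl acetal
Product: 20 aldehyde (C7 = CHO)
Conditions: PPTS, acetone/H2O, 45 °C
Reagents that add atoms: water, O
Why: Mild acid-catalysed acetal hydrolysis frees the C7 aldehyde while the secondary TBS ether and the alkenes should survive.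

Step 13
Reactants: 20 aldehyde
Product: 21 Z,Z dienyl iodide (C7=C8, iodine on C8 cis to C6)
Conditions: [Ph3PCH(I)CH3]I, NaN(SiMe3)2, THF, −78 °C
Reagents that add atoms: (1-iodoethyl)triphenylphosphonium iodide, CC(I)[P+](c1ccccc1)(c1ccccc1)c1ccccc1.[I-]
Why: A second Stork–Zhao olefination should give the Z iodoalkene at C7=C8.

Step 14
Reactants: 21 Z,Z dienyl iodide
Product: 23 bicyclo[9.3.2]hexadecatriene silyl ether, via alkylborane 22 (not isolated)
Conditions: 9-BBN-H, THF, rt; then slow addition to PdCl2(dppf) (10 mol %), AsPh3, Cs2CO3, THF/DMF/H2O, 50 °C (1 mM)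
Reagents that add atoms: none
Why: Intramolecular B-alkyl Suzuki–Miyaura macrocyclisation: the borane should add only to the monosubstituted vinyl group (boron on C9), and high dilution should allow C8–C9 coupling with retention to close the 13-membered ring.

Step 15
Reactants: 23 bicyclo[9.3.2]hexadecatriene silyl ether
Product: 24 bicyclic homoallylic alcohol (12-OH)
Conditions: Bu4NF, THF, rt
Reagents that add atoms: none
Why: Fluoride-mediated desilylation frees the C12 hydroxyl that is needed as directing group.

Step 16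
Reactants: 24 bicyclic homoallylic alcohol
Product: 25 15,16-epoxy alcohol (oxirane oxygen cis to 12-OH)
Conditions: VO(acac)2 (5 mol %), t-BuOOH, CH2Cl2, 0 °C to rt
Reagents that add atoms: tert-butyl hydroperoxide, CC(C)(C)OO
Why: Vanadium-catalysed hydroxyl-directed epoxidation: the homoallylic C12 alkoxide should deliver oxygen only to the C15=C16 alkene and to its face cis to the hydroxyl (cis to C2, trans to C10), since the other trisubstituted alkenes have no suitably placed hydroxyl.

Step 17
Reactants: 25 15,16-epoxy alcohol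
Product: 26 epoxy triethylsilyl ether
Conditions: Et3SiCl, imidazole, DMAP (cat.), CH2Cl2, 0 °C
Reagents that add atoms: chlorotriethylsilane, CC[Si](CC)(CC)Cl
Why: Base-mediated silylation (no Lewis-acidic silyl triflate, so the oxirane survives) masks the hydroxyl that would otherwise bind the aluminium reagent.

Step 18
Reactants: 26 epoxy triethylsilyl ether
Product: 27 bicyclo[9.3.1]pentadecadiene-15-carbaldehyde (12-OTES)
Conditions: MeAl(OAr)2 (Ar = 4-bromo-2,6-di-tert-butylphenyl, MABR; 1.2 equiv), CH2Cl2, −78 to −20 °C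
Reagents that add atoms: none
Why: Lewis-acid-promoted epoxide-to-aldehyde (Meinwald, semipinacol) rearrangement: the bulky aluminium phenoxide ionises the oxirane at tertiary C15 while C11 migrates from C16 to C15 antiperiplanar to the breaking C15–O bond and C16 collapses to the formyl group. The closest known reaction type is the MABR-mediated rearrangement of trisubstituted epoxides to α-quaternary aldehydes, together with the ring contraction of 1-alkylcycloalkene oxides to 1-alkylcycloalkanecarbaldehydes. No ring is closed by a new cyclisation: the C11–C15 bond formed by the suprafacial 1,2-shift turns the seven-membered ring into the cyclohexane C1–C14–C13–C12–C11–C15 and the 13-membered carbocycle into the 12-membered one in the same event. The only new stereocentre, C15, is set by inversion at C15 with respect to the oxirane oxygen (placed in step 16 by the C12 hydroxyl), so the formyl group ends up on the former oxirane face, cis to C2 and trans to C10, while C11 migrates with retention. The step needs the alkyl shift of C11 to win over the hydride shift from C16 and over capture of the C15 cation by the C3=C4, C7=C8 or side-chain alkenes. The oxophilic, non-nucleophilic and very bulky Lewis acid at low temperature favours concerted anti migration of carbon, and no alkene can reach C15 through a five- or six-membered transition state with Markovnikov polarity.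

Step 19
Reactants: 27 bicyclo[9.3.1]pentadecadiene-15-carbaldehyde
Product: 28 primary alcohol (15-CH2OH; 12-OTES)
Conditions: NaBH4, MeOH/THF, 0 °C
Reagents that add atoms: none
Why: Borohydride carbonyl reduction takes the hindered aldehyde to the neopentyl alcohol so that the C12 ketone can later be epoxidised without a competing carbonyl group.

Step 20
Reactants: 28 primary alcohol
Product: 29 bis(silyl ether) (15-CH2OTBS; 12-OTES)
Conditions: TBSOTf, 2,6-lutidine, CH2Cl2, −20 °C
Reagents that add atoms: tert-butyldimethylsilyl trifluoromethanesulfonate, CC(C)(C)[Si](C)(C)OS(=O)(=O)C(F)(F)F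
Why: Silyl triflate silylation of the hindered primary alcohol gives a TBS ether that is orthogonal to the secondary TES ether.

Step 21
Reactants: 29 bis(silyl ether)
Product: 31 C12 ketone (15-CH2OTBS), via secondary alcohol 30 (not isolated)
Conditions: IBX, DMSO, rt
Reagents that add atoms: none
Why: One-pot IBX-mediated cleavage of the triethylsilyl ether and oxidation of the liberated secondary alcohol (hypervalent iodine oxidation) should give the ketone while the TBS ether is untouched.

Step 22
Reactants: 31 C12 ketone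
Product: 32 spiro-oxirane silyl ether
Conditions: Me3SI, KN(SiMe3)2, THF, −10 to 0 °C
Reagents that add atoms: trimethylsulfonium iodide, C[S+](C)C.[I-]
Why: Corey–Chaykovsky epoxidation: irreversible addition of dimethylsulfonium methylide to the C12 carbonyl is expected from the face anti to the adjacent C10 substituent on C11 (the face of H-11), which places the new CH2 cis to C16 and the oxygen cis to C10; the low temperature should keep the enolisable C11 centre intact.

Step 23
Reactants: 32 spiro-oxirane silyl ether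
Product: 33 spiro-oxirane primary alcohol
Conditions: Bu4NF, THF, rt
Reagents that add atoms: none
Why: Fluoride desilylation frees the primary alcohol; the oxirane is inert to fluoride.

Step 24
Reactants: 33 spiro-oxirane primary alcohol
Product: 34 target aldehyde
Conditions: Dess–Martin periodinane, NaHCO3, CH2Cl2, 0 °C to rt
Reagents that add atoms: none
Why: Buffered Dess–Martin oxidation should convert the neopentyl alcohol into the non-enolisable aldehyde without opening the acid-sensitive spiro-oxirane.

**Compound list**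

1 | cyclohepta-1,3-diene | C1=CC=CCCC1 | starting material
2 | 6,7-dioxabicyclo[3.2.2]non-8-ene (meso) | C1CC[C@@H]2C=C[C@H]1OO2 | intermediate
3 | (R)-4-hydroxycyclohept-2-en-1-one | O=C1C=C[C@H](O)CCC1 | intermediate
4 | (R)-4-(tert-butyldimethylsilyloxy)cyclohept-2-en-1-one | O=C1C=C[C@H](O[Si](C)(C)C(C)(C)C)CCC1 | intermediate
5 | 4-(tert-butyldimethylsilyloxy)-1-(triethylsilyloxy)-3-vinylcyclohept-1-ene, 3,4-trans | CC[Si](CC)(CC)OC1=C[C@@H](C=C)[C@H](O[Si](C)(C)C(C)(C)C)CCC1 | intermediate
6 | 1,2-epoxide of 5, oxirane oxygen trans to vinyl (not isolated) | CC[Si](CC)(CC)O[C@@]12O[C@@H]1[C@@H](C=C)[C@H](O[Si](C)(C)C(C)(C)C)CCC2 | intermediate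
7 | 4-(tert-butyldimethylsilyloxy)-2-(triethylsilyloxy)-3-vinylcycloheptan-1-one; 2-OTES and 4-OTBS cis, both trans to 3-vinyl | O=C1CCC[C@@H](O[Si](C)(C)C(C)(C)C)[C@H](C=C)[C@H]1O[Si](CC)(CC)CC | intermediate
8 | 5-(tert-butyldimethylsilyloxy)-7-(triethylsilyloxy)-6-vinylcyclohept-1-en-1-yl trifluoromethanesulfonate (configuration as in 7) | O=S(=O)(OC1=CCC[C@@H](O[Si](C)(C)C(C)(C)C)[C@H](C=C)[C@H]1O[Si](CC)(CC)CC)C(F)(F)F | intermediate
9 | 5-bromo-2-methylpent-2-ene | CC(C)=CCCBr | starting material
10 | (4-methylpent-3-en-1-yl)magnesium bromide (not isolated) | CC(C)=CCC[Mg]Br | intermediate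
11 | triethylsilyl ether of 12 (not isolated) | CC(C)=CCCC1=CCC[C@@H](O[Si](C)(C)C(C)(C)C)[C@H](C=C)[C@H]1O[Si](CC)(CC)CC | intermediate
12 | 6-(tert-butyldimethylsilyloxy)-2-(4-methylpent-3-en-1-yl)-7-vinylcyclohept-2-en-1-ol; 1-OH and 6-OTBS cis, both trans to 7-vinyl | CC(C)=CCCC1=CCC[C@@H](O[Si](C)(C)C(C)(C)C)[C@H](C=C)[C@H]1O | intermediate
13 | mixed ketene acetal of 12 (O-ethyl, O-cycloheptenyl; not isolated) | CC(C)=CCCC1=CCC[C@@H](O[Si](C)(C)C(C)(C)C)[C@H](C=C)[C@H]1OC(=C)OCC | intermediate
14 | ethyl 2-[5-(tert-butyldimethylsilyloxy)-2-(4-methylpent-3-en-1-yl)-4-vinylcyclohept-2-en-1-yl]acetate; acetate arm cis to 5-OTBS, trans to 4-vinyl | CC(C)=CCCC1=C[C@@H](C=C)[C@H](O[Si](C)(C)C(C)(C)C)CC[C@@H]1CC(=O)OCC | intermediate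
15 | the corresponding acetaldehyde (C3 = CHO) | CC(C)=CCCC1=C[C@@H](C=C)[C@H](O[Si](C)(C)C(C)(C)C)CC[C@@H]1CC=O | intermediate
16 | cycloheptene of 15 with a (Z)-3-iodobut-2-en-1-yl arm on C1 | CC(C)=CCCC1=C[C@@H](C=C)[C@H](O[Si](C)(C)C(C)(C)C)CC[C@@H]1C/C=C(/C)I | intermediate
17 | 3,3-dimethoxyprop-1-ene (acrolein dimethyl acetal) | C=CC(OC)OC | starting material
18 | 9-(3,3-dimethoxypropyl)-9-borabicyclo[3.3.1]nonane (not isolated) | COC(CCB1C2CCCC1CCC2)OC | intermediate
19 | cycloheptene with a (Z)-6,6-dimethoxy-3-methylhex-2-en-1-yl arm on C1 | CC(C)=CCCC1=C[C@@H](C=C)[C@H](O[Si](C)(C)C(C)(C)C)CC[C@@H]1C/C=C(/C)CCC(OC)OC | intermediate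
20 | cycloheptene with a (Z)-3-methyl-6-oxohex-2-en-1-yl arm on C1 | CC(C)=CCCC1=C[C@@H](C=C)[C@H](O[Si](C)(C)C(C)(C)C)CC[C@@H]1C/C=C(/C)CCC=O | intermediate
21 | cycloheptene with a (2Z,6Z)-7-iodo-3-methylocta-2,6-dien-1-yl arm on C1 and vinyl on C11 | CC(C)=CCCC1=C[C@@H](C=C)[C@H](O[Si](C)(C)C(C)(C)C)CC[C@@H]1C/C=C(/C)CC/C=C(/C)I | intermediate
22 | 9-BBN adduct of 21 at the vinyl group (boron on C9; not isolated) | CC(C)=CCCC1=C[C@@H](CCB2C3CCCC2CCC3)[C@H](O[Si](C)(C)C(C)(C)C)CC[C@@H]1C/C=C(/C)CC/C=C(/C)I | intermediate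
23 | (3Z,7Z)-12-(tert-butyldimethylsilyloxy)-4,8-dimethyl-15-(4-methylpent-3-en-1-yl)bicyclo[9.3.2]hexadeca-3,7,15-triene; C2 and C10 trans on the cycloheptene, 12-O cis to C2 | CC(C)=CCCC1=C[C@@H]2[C@H](O[Si](C)(C)C(C)(C)C)CC[C@@H]1C/C=C(/C)CC/C=C(/C)CC2 | intermediate
24 | the 12-ol of 23 | CC(C)=CCCC1=C[C@@H]2[C@H](O)CC[C@@H]1C/C=C(/C)CC/C=C(/C)CC2 | intermediate
25 | 15,16-epoxide of 24, oxirane oxygen cis to 12-OH | CC(C)=CCC[C@@]12O[C@@H]1[C@@H]3[C@H](O)CC[C@@H]2C/C=C(/C)CC/C=C(/C)CC3 | intermediate
26 | 12-O-triethylsilyl ether of 25 | CC(C)=CCC[C@@]12O[C@@H]1[C@@H]3[C@H](O[Si](CC)(CC)CC)CC[C@@H]2C/C=C(/C)CC/C=C(/C)CC3 | intermediate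
27 | (3Z,7Z)-4,8-dimethyl-15-(4-methylpent-3-en-1-yl)-12-(triethylsilyloxy)bicyclo[9.3.1]pentadeca-3,7-diene-15-carbaldehyde; CHO cis to C2 and to 12-O, C2 and C10 trans | CC(C)=CCC[C@]1(C=O)[C@H]2C/C=C(/C)CC/C=C(/C)CC[C@H]1[C@@H](CC2)O[Si](CC)(CC)CC | intermediate
28 | the 15-hydroxymethyl analogue of 27 | CC(C)=CCC[C@]1(CO)[C@H]2C/C=C(/C)CC/C=C(/C)CC[C@H]1[C@@H](CC2)O[Si](CC)(CC)CC | intermediate
29 | 15-(tert-butyldimethylsilyloxymethyl)-12-(triethylsilyloxy) analogue | CC(C)=CCC[C@]1(CO[Si](C)(C)C(C)(C)C)[C@H]2C/C=C(/C)CC/C=C(/C)CC[C@H]1[C@@H](CC2)O[Si](CC)(CC)CC | intermediate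
30 | the 12-ol of 29 (not isolated) | CC(C)=CCC[C@]1(CO[Si](C)(C)C(C)(C)C)[C@H]2C/C=C(/C)CC/C=C(/C)CC[C@H]1[C@@H](CC2)O | intermediate
31 | the 12-ketone | CC(C)=CCC[C@]1(CO[Si](C)(C)C(C)(C)C)[C@H]2C/C=C(/C)CC/C=C(/C)CC[C@H]1C(=O)CC2 | intermediate
32 | spiro[bicyclo[9.3.1]pentadecadiene-12,2'-oxirane] with 15-CH2OTBS; oxirane oxygen cis to C10 | CC(C)=CCC[C@]1(CO[Si](C)(C)C(C)(C)C)[C@H]2C/C=C(/C)CC/C=C(/C)CC[C@H]1[C@@]1(CC2)CO1 | intermediate
33 | the 15-hydroxymethyl spiro-oxirane | CC(C)=CCC[C@]1(CO)[C@H]2C/C=C(/C)CC/C=C(/C)CC[C@H]1[C@@]1(CC2)CO1 | intermediate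
34 | (3Z,7Z)-4,8-dimethyl-15-(4-methylpent-3-en-1-yl)spiro[bicyclo[9.3.1]pentadeca-3,7-diene-12,2'-oxirane]-15-carbaldehyde (CNP0283574.1) | CC(C)=CCC[C@]1(C=O)[C@H]2C/C=C(/C)CC/C=C(/C)CC[C@H]1[C@@]1(CC2)CO1 | target

**Step count and risks**

Total: 24 steps. Longest linear sequence: 24 steps (1 to 34); 9 and 17 are purchased and enter directly.

Steps most likely to fail:

1. Step 18 (ring contraction on the macrobicycle). The process at risk is the partition of the ionising epoxide: a hydride shift from C16 (giving the cycloheptanone), transannular capture of the C15 cation by the C3=C4 or C7=C8 alkene, or slow complexation of the hindered oxirane could compete with the shift of C11. Fallback: contract the ring before the macrocycle is closed, from 21 back to 29. Bu4NF on 21 would give the seco homoallylic alcohol F1. VO(acac)2 with t-BuOOH would give the cis epoxy alcohol F2, and Et3SiCl with imidazole the epoxy silyl ether F3. MABR would then rearrange this monocyclic epoxide, which has no transannular alkene and a more open oxirane, to the cyclohexanecarbaldehyde F4. NaBH4 would give the primary alcohol F5 and TBSOTf the bis(silyl ether) F6. Hydroboration of the C11 vinyl group of F6 with 9-BBN-H and coupling with the C8 iodide under the conditions of step 14 would close the 12-membered ring directly and give 29.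

2. Step 14 (macrocyclisation). The process at risk is ring closure onto arms that are trans on the cycloheptene: intermolecular coupling or loss of the borane (protodeboronation, β-hydride elimination) could outrun cyclisation in the basic aqueous medium. Fallback: close the same bond through an isolable alkyl iodide and an organozinc, from 21 back to 23. Hydroboration of 21 with 9-BBN-H and oxidation with NaOH/H2O2 would give the primary alcohol F7. I2, PPh3 and imidazole would give the primary iodide F8. Zinc dust with LiCl in THF would insert only into the alkyl C–I bond, and Pd(PPh3)4 under high dilution would close the ring by intramolecular Negishi coupling to give 23.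

3. Step 8 (Johnson–Claisen rearrangement). The process at risk is the [3,3] shift onto the congested C1: acid-promoted dehydration of the hindered allylic alcohol to a diene, or incomplete ketene acetal formation, could prevail at the temperature needed. Fallback: allylic substitution with a malonate, from 12 back to 15. ClCO2Me and pyridine would give the allylic methyl carbonate F9. Pd(PPh3)4 with dimethyl malonate (Tsuji–Trost alkylation, net retention, attack at the less hindered C1 terminus) would give the malonate F10 with the same configuration at C1. Krapcho demethoxycarbonylation (NaCl, wet DMSO, 150 °C) would give the methyl ester F11, and i-Bu2AlH at −78 °C would give 15.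

**Further compounds**

F1 | step 18 | 12-ol of 21 (seco homoallylic alcohol) | CC(C)=CCCC1=C[C@@H](C=C)[C@H](O)CC[C@@H]1C/C=C(/C)CC/C=C(/C)I
F2 | step 18 | 15,16-epoxide of F1, oxirane oxygen cis to 12-OH | CC(C)=CCC[C@@]12O[C@@H]1[C@@H](C=C)[C@H](O)CC[C@@H]2C/C=C(/C)CC/C=C(/C)I
F3 | step 18 | 12-O-triethylsilyl ether of F2 | CC(C)=CCC[C@@]12O[C@@H]1[C@@H](C=C)[C@H](O[Si](CC)(CC)CC)CC[C@@H]2C/C=C(/C)CC/C=C(/C)I
F4 | step 18 | monocyclic cyclohexanecarbaldehyde (C15 quaternary; C1 dienyl iodide arm, C11 vinyl, 12-OTES) | CC(C)=CCC[C@]1(C=O)[C@@H](C/C=C(/C)CC/C=C(/C)I)CC[C@@H](O[Si](CC)(CC)CC)[C@@H]1C=C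
F5 | step 18 | 15-hydroxymethyl analogue of F4 | CC(C)=CCC[C@]1(CO)[C@@H](C/C=C(/C)CC/C=C(/C)I)CC[C@@H](O[Si](CC)(CC)CC)[C@@H]1C=C
F6 | step 18 | 15-(tert-butyldimethylsilyloxymethyl) analogue of F4 | CC(C)=CCC[C@]1(CO[Si](C)(C)C(C)(C)C)[C@@H](C/C=C(/C)CC/C=C(/C)I)CC[C@@H](O[Si](CC)(CC)CC)[C@@H]1C=C
F7 | step 14 | primary alcohol from 21 (C11–CH2CH2OH) | CC(C)=CCCC1=C[C@@H](CCO)[C@H](O[Si](C)(C)C(C)(C)C)CC[C@@H]1C/C=C(/C)CC/C=C(/C)I
F8 | step 14 | primary iodide (C11–CH2CH2I) | CC(C)=CCCC1=C[C@@H](CCI)[C@H](O[Si](C)(C)C(C)(C)C)CC[C@@H]1C/C=C(/C)CC/C=C(/C)I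
F9 | step 8 | methyl carbonate of 12 | CC(C)=CCCC1=CCC[C@@H](O[Si](C)(C)C(C)(C)C)[C@H](C=C)[C@H]1OC(=O)OC
F10 | step 8 | dimethyl malonate at C1 (configuration at C1 as in 14) | CC(C)=CCCC1=C[C@@H](C=C)[C@H](O[Si](C)(C)C(C)(C)C)CC[C@@H]1C(C(=O)OC)C(=O)OC
F11 | step 8 | methyl ester analogue of 14 | CC(C)=CCCC1=C[C@@H](C=C)[C@H](O[Si](C)(C)C(C)(C)C)CC[C@@H]1CC(=O)OC
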